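The readings are calculated on assumed constants; the scatter is artificial.

**The ratio.** Hold single product against substrate consumed. This capture share, an integral selectivity, is what you carry. At the last zeta reading, 46.8% stands against 84.6% consumed, a share of 55.3%.

the same everywhere: substrate 0.23 M
- zeta: partner 2 equiv; run made earlier
- beta: partner 4.5 equiv; run made earlier
- flask: partner 3.00 equiv; time 2.0 h

| run | time / min | single product / % | substrate / % |
|---|---|---|---|
| zeta | 10.0 | 19.4 | 68.9 |
| zeta | 25.0 | 33.0 | 45.0 |
| zeta | 50.0 | 42.9 | 24.9 |
| zeta | 80.0 | 46.8 | 15.4 |
| beta | 20.0 | 40.2 | 20.6 |
| beta | 40.0 | 42.9 | 6.5 |
| beta | 50.0 | 41.5 | 3.0 |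
| beta | 80.0 | 33.8 | 0.7 |

(readings scatter by 0.5 percentage points)

- the analysis behind the earlier runs scatters by 0.5 percentage points, standard deviation
- a reading or a percentage of single product counts all its forms, free or not

* equivalents of partner to substrate, everything else as given, that leave most single product at 2.0 h
* the amount of single product then, in percent of the substrate charged
* the amount of single product with the amounts as given

**Turning time.** By hand, longer time consumes more substrate but also exposes single product to partner for longer. The beta run shows both: it reads 42.9% at 40.0 min, then 33.8% at 80.0 min. At 50.0 min, with 3.0% substrate left, its share reads 42.8%, lower than the zeta share.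

**Turning partner.** The logarithm of charged over remaining [substrate] equals a constant times the time integral of [partner], so more partner reaches a given conversion sooner. Ignoring partner consumed, equivalents times time stands 1.60 times higher in the flask than at that beta reading. I therefore expect the flask at or past that conversion, and commit to 41.5% or a little under. The best charge should end nearer the zeta conversion.

**The forecast.** It gives 1.8 equiv (1.5 equiv to 2.1 equiv) as the best charge, 47.8% (46.5% to 49.5%) there, and 39% (36.5% to 41.5%) for the flask, “already well past the maximum”.

**The result.** The best charge is 1.93 equiv, giving 47.7%, and the flask gives 41.1%.

    substrate + partner → single product (k = 0.0643 /M/min)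
    crystals ⇌ single product, rate k2*(cs2 - [single product]) while solid is left; crystals form when [single product] > cs2 (solubility = 13.0 mM, k = 0.431 /min)
    substrate + partner → other mono adduct (k = 0.0258 /M/min)
    partner + other mono adduct → double product (k = 0.0897 /M/min)
    partner → decomposed reagent (k = 0.00167 /min)
    partner + single product → double product (k = 0.0970 /M/min)

**The share again.** The flask keeps 1.7% substrate at 2.00 h, so its capture share is 41.8%. A run of this flask with that much substrate left and a share above 42.2% or below 37.1% would fall outside the forecast range. A neighbour flask charged with 1.80 equiv keeps 12.6% substrate, so the zeta share gives 48.3% there, and that neighbour holds 47.5% single product.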